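Target numbering: C1 (quaternary carbinol), C2 (OAc), C3 (OBz), C4=C5, C6 (ketone), C7 (CH2OBz). The cyclohexenone ring is cut at C3–C4. C3 is an allylic carbinol carbon bound to C4, the β-carbon of the C4=C5–C6(=O) enone, so the ring can be closed by adding a C4 vinylmetal to a C3 formyl group. One Nozaki–Hiyama–Kishi cyclisation forms the C3–C4 bond, the six-membered ring and the C3 stereocentre with the enone in place. Its precursor is an L-arabinose-derived cis-dioxolane carrying the C3 aldehyde and the (Z)-β-iodoacryloyl unit (C6–C4) on one face, with C1, C2 and the silylated C7 arm set.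

Key step: step 8

Assumption: the anomeric centres of 2, 4, 6 and 7 and the propargylic carbinol of 9 form as mixtures and are left unassigned, because each later becomes a carbonyl carbon. Sugar numbering is used up to 7 and target numbering from 9 on. Erythrose C1, C2, C3 and C4 become C6, C1, C2 and C3 of the target, the formaldehyde carbon becomes C7, and the ethynyl carbons become C5 and C4.

Step 1
Reactants: 1 L-arabinose
Product: 2 3,4-O-isopropylidene-L-arabinopyranose
Conditions: 2,2-dimethoxypropane, TsOH·H2O (cat.), DMF, rt
Reagents that add atoms: 2,2-dimethoxypropane, COC(C)(C)OC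
Why: Acid-catalysed transacetalisation should place the isopropylidene group on the only cis-vicinal diol of the pyranose (O3/O4), leaving the C1/C2 glycol free for cleavage, and touches no stereocentre.

Step 2
Reactants: 2 3,4-O-isopropylidene-L-arabinopyranose
Product: 4 2,3-O-isopropylidene-L-erythrofuranose, via 4-O-formyl-2,3-O-isopropylidene-L-erythrose 3 (not isolated)
Conditions: NaIO4, H2O, 0 °C → rt; then Na2CO3, rt
Reagents that add atoms: none
Why: Periodate glycol cleavage (Malaprade reaction) excises arabinose C1 as a formate ester that carbonate hydrolyses, so C3 and C4 of arabinose survive unchanged as C2 and C3 of L-erythrose, which closes to the cis-fused lactol.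

Step 3
Reactants: 4 2,3-O-isopropylidene-L-erythrofuranose; 5 formaldehyde
Product: 6 2-C-(hydroxymethyl)-2,3-O-isopropylidene-L-erythrofuranose
Conditions: 37% aq. HCHO (excess), K2CO3, MeOH, 65 °C
Reagents that add atoms: none
Why: In this crossed aldol addition the open-chain aldehyde enolises towards C2 and formaldehyde attacks the enolate face anti to the C4 arm; only the isomer with the formyl group cis to C4–OH can close to the cis-fused lactol, so the reversible reaction funnels to 6 and the quaternary centre (C1 of the target) is set by the neighbouring stereocentre (C2 of the target).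

Step 4
Reactants: 6 2-C-(hydroxymethyl)-2,3-O-isopropylidene-L-erythrofuranose
Product: 7 2-C-[(tert-butyldimethylsilyloxy)methyl]-2,3-O-isopropylidene-L-erythrofuranose
Conditions: TBSCl (1.05 equiv), imidazole, CH2Cl2, 0 °C
Reagents that add atoms: tert-butyldimethylsilyl chloride, CC(C)(C)[Si](C)(C)Cl
Why: Silylation of the primary hydroxyl (the future C7 oxygen) should outrun that of the hindered hemiacetal hydroxyl next to the quaternary carbon, as in the usual primary-selective silylation of furanose lactols.

Step 5
Reactants: 7 2-C-[(tert-butyldimethylsilyloxy)methyl]-2,3-O-isopropylidene-L-erythrofuranose; 8 ethynylmagnesium bromide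
Product: 9 1-[(4R,5S)-4-[(tert-butyldimethylsilyloxy)methyl]-5-(hydroxymethyl)-2,2-dimethyl-1,3-dioxolan-4-yl]prop-2-yn-1-ol (C6 carbinol epimers)
Conditions: HC≡CMgBr (4 equiv), THF, 0 °C → rt; aq. NH4Cl
Reagents that add atoms: none
Why: Grignard addition to the open-chain aldehyde tautomer of the lactol (the first equivalent deprotonates the lactol hydroxyl) installs C5 and C4 and frees the primary C3 hydroxyl; the new C6 carbinol centre needs no control because it is oxidised in the next step.

Step 6
Reactants: 9 ethynyl diol
Product: 11 (4R,5S)-5-[(tert-butyldimethylsilyloxy)methyl]-2,2-dimethyl-5-(prop-2-ynoyl)-1,3-dioxolane-4-carbaldehyde, via bis(alkoxydimethylsulfonium) dichloride 10 (not isolated)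
Conditions: (COCl)2 (5 equiv), DMSO (10 equiv), CH2Cl2, −78 °C; then iPr2NEt, −78 → −20 °C
Reagents that add atoms: none
Why: In this Swern oxidation both hydroxyls are converted into alkoxysulfonium ions before any carbonyl exists, so ketone and aldehyde appear together on adding base and no hydroxy aldehyde remains to close to a lactol and be over-oxidised to a lactone (the weakness of periodinane or oxoammonium oxidants on a cis-1,4-diol), while the hindered base and low temperature protect the C2 centre α to the aldehyde.

Step 7
Reactants: 11 ynone aldehyde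
Product: 12 (4R,5S)-5-[(tert-butyldimethylsilyloxy)methyl]-5-[(2Z)-3-iodoprop-2-enoyl]-2,2-dimethyl-1,3-dioxolane-4-carbaldehyde
Conditions: NaI (2 equiv), AcOH, rt, dark, short reaction time
Reagents that add atoms: sodium iodide, [Na+].[I-]
Why: In this conjugate hydroiodination iodide adds to the alkyne terminus C4 and the allenol is protonated at C5 from the side of the small C4 hydrogen, giving the kinetic (Z)-β-iodoenone by overall anti addition, while aldehyde, acetonide and silyl ether should tolerate anhydrous acetic acid.

Step 8
Reactants: 12 (Z)-β-iodoenone aldehyde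
Product: 14 (1S,2S,3R)-3-hydroxy-1,2-(isopropylidenedioxy)-1-[(tert-butyldimethylsilyloxy)methyl]cyclohex-4-en-6-one (target numbering), via C4 vinylchromium dichloride 13 (not isolated)
Conditions: CrCl2 (8 equiv), NiCl2 (0.1 equiv), degassed DMSO (0.005 M), rt; aq. potassium sodium tartrate (KNaC4H4O6) work-up
Reagents that add atoms: none
Why: Zerovalent nickel, formed from NiCl2 by divalent chromium, inserts into the C4–I bond of 12 and hands the vinyl group to trivalent chromium; the resulting vinylchromium 13 adds to the aldehyde but not to the C6 ketone, an intramolecular Nozaki–Hiyama–Kishi reaction whose closest precedent is the addition of (Z)-β-iodo enones and enoates to aldehydes. The carbocycle closes in the 6-exo-trig mode at the C3 carbonyl; the (Z)-alkene and the cis-dioxolane hold C4 and C3 close together, so the C4=C5–C6(=O) enone emerges complete. The only new stereocentre, C3, is controlled by C2 and the fused dioxolane: in the half-chair transition state the C7 arm on C1 sits equatorial, the C2–O bond is then equatorial and antiperiplanar to the forming C3–C4 bond (polar Felkin–Anh arrangement), and the chromium-bound aldehyde oxygen takes the pseudo-equatorial site away from the axial C1–O bond, which places the C3 hydroxyl trans to the C2 oxygen. The step needs aldehyde-over-ketone chemoselectivity, which the low basicity and carbonyl selectivity of organochromium reagents provide, and cyclisation over intermolecular coupling, which high dilution and the cis-dioxolane template provide.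

Step 9
Reactants: 14 hydroxy enone silyl ether
Product: 15 (1S,2S,3R)-3-hydroxy-1-(hydroxymethyl)-1,2-(isopropylidenedioxy)cyclohex-4-en-6-one (target numbering)
Conditions: HF·pyridine, pyridine, THF, 0 °C → rt
Reagents that add atoms: none
Why: Buffered fluoride-mediated desilylation should free the primary C7 hydroxyl without touching the acetonide or the γ-hydroxy enone, which a basic fluoride source could damage.

Step 10
Reactants: 15 enone diol
Product: 16 (1S,2S,3R)-3-benzoyloxy-1-(benzoyloxymethyl)-1,2-(isopropylidenedioxy)cyclohex-4-en-6-one (zeylenone acetonide)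
Conditions: BzCl (3 equiv), pyridine, DMAP (cat.), CH2Cl2, 0 °C → rt
Reagents that add atoms: benzoyl chloride, O=C(Cl)c1ccccc1
Why: Nucleophile-catalysed O-acylation esterifies both free hydroxyls (primary C7 and allylic C3) with retention at C3, and no selectivity is needed because O1 and O2 are locked in the acetonide.

Step 11
Reactants: 16 zeylenone acetonide
Product: 17 zeylenone, (1S,2S,3R)-3-benzoyloxy-1-(benzoyloxymethyl)-1,2-dihydroxycyclohex-4-en-6-one
Conditions: TFA/H2O (9:1), 0 °C
Reagents that add atoms: none
Why: Acid-catalysed acetal hydrolysis should release the cis-1,2-diol, since benzoates and the enone tolerate cold aqueous acid and acyl migration is slow without base.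

Step 12
Reactants: 17 zeylenone
Product: 18 2-O-acetylzeylenone, (1S,2S,3R)-2-acetoxy-3-benzoyloxy-1-(benzoyloxymethyl)-1-hydroxycyclohex-4-en-6-one
Conditions: Ac2O (1.5 equiv), pyridine, DMAP (cat.), CH2Cl2, 0 °C
Reagents that add atoms: acetic anhydride, CC(=O)OC(C)=O
Why: Acetylation should occur only at the secondary C2 hydroxyl because the tertiary C1 hydroxyl on the quaternary carbon α to the ketone is far less reactive, and C2 keeps its configuration since its C–O bond is not broken.

Compound list
1 | L-arabinose | O=C[C@H](O)[C@@H](O)[C@@H](O)CO | starting material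
2 | 3,4-O-isopropylidene-L-arabinopyranose (anomeric mixture) | OC1OC[C@@H]2OC(C)(C)O[C@@H]2[C@H]1O | intermediate
3 | 4-O-formyl-2,3-O-isopropylidene-L-erythrose (not isolated) | O=COC[C@@H]1OC(C)(C)O[C@@H]1C=O | intermediate
4 | 2,3-O-isopropylidene-L-erythrofuranose (lactol of 2,3-O-isopropylidene-L-erythrose, anomeric mixture) | OC1OC[C@@H]2OC(C)(C)O[C@H]12 | intermediate
5 | formaldehyde | C=O | starting material
6 | 2-C-(hydroxymethyl)-2,3-O-isopropylidene-L-erythrofuranose (anomeric mixture) | OC1OC[C@@H]2OC(C)(C)O[C@]12CO | intermediate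
7 | 2-C-[(tert-butyldimethylsilyloxy)methyl]-2,3-O-isopropylidene-L-erythrofuranose (anomeric mixture) | OC1OC[C@@H]2OC(C)(C)O[C@]12CO[Si](C)(C)C(C)(C)C | intermediate
8 | ethynylmagnesium bromide | C#C[Mg]Br | starting material
9 | 1-[(4R,5S)-4-[(tert-butyldimethylsilyloxy)methyl]-5-(hydroxymethyl)-2,2-dimethyl-1,3-dioxolan-4-yl]prop-2-yn-1-ol (carbinol epimers) | C#CC(O)[C@@]1(CO[Si](C)(C)C(C)(C)C)OC(C)(C)O[C@H]1CO | intermediate
10 | bis(alkoxydimethylsulfonium) dichloride of diol 9 (not isolated) | C#CC(O[S+](C)C)[C@@]1(CO[Si](C)(C)C(C)(C)C)OC(C)(C)O[C@H]1CO[S+](C)C.[Cl-].[Cl-] | intermediate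
11 | (4R,5S)-5-[(tert-butyldimethylsilyloxy)methyl]-2,2-dimethyl-5-(prop-2-ynoyl)-1,3-dioxolane-4-carbaldehyde | C#CC(=O)[C@@]1(CO[Si](C)(C)C(C)(C)C)OC(C)(C)O[C@H]1C=O | intermediate
12 | (4R,5S)-5-[(tert-butyldimethylsilyloxy)methyl]-5-[(2Z)-3-iodoprop-2-enoyl]-2,2-dimethyl-1,3-dioxolane-4-carbaldehyde (key-step precursor) | O=C[C@@H]1OC(C)(C)O[C@]1(CO[Si](C)(C)C(C)(C)C)C(=O)/C=C\I | intermediate
13 | C4 vinylchromium dichloride derived from 12 (trivalent chromium, not isolated) | O=C[C@@H]1OC(C)(C)O[C@]1(CO[Si](C)(C)C(C)(C)C)C(=O)/C=C\[Cr](Cl)Cl | intermediate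
14 | (1S,2S,3R)-3-hydroxy-1,2-(isopropylidenedioxy)-1-[(tert-butyldimethylsilyloxy)methyl]cyclohex-4-en-6-one (target numbering; C3–OH trans to C2–O; key-step product) | CC1(C)O[C@H]2[C@H](O)C=CC(=O)[C@@]2(CO[Si](C)(C)C(C)(C)C)O1 | intermediate
15 | (1S,2S,3R)-3-hydroxy-1-(hydroxymethyl)-1,2-(isopropylidenedioxy)cyclohex-4-en-6-one (target numbering) | CC1(C)O[C@H]2[C@H](O)C=CC(=O)[C@@]2(CO)O1 | intermediate
16 | (1S,2S,3R)-3-benzoyloxy-1-(benzoyloxymethyl)-1,2-(isopropylidenedioxy)cyclohex-4-en-6-one (zeylenone acetonide) | CC1(C)O[C@H]2[C@H](OC(=O)c3ccccc3)C=CC(=O)[C@@]2(COC(=O)c3ccccc3)O1 | intermediate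
17 | zeylenone, (1S,2S,3R)-3-benzoyloxy-1-(benzoyloxymethyl)-1,2-dihydroxycyclohex-4-en-6-one (target numbering) | O[C@H]1[C@H](OC(=O)c2ccccc2)C=CC(=O)[C@]1(O)COC(=O)c1ccccc1 | intermediate
18 | 2-O-acetylzeylenone, (1S,2S,3R)-2-acetoxy-3-benzoyloxy-1-(benzoyloxymethyl)-1-hydroxycyclohex-4-en-6-one (target numbering) | CC(=O)O[C@H]1[C@H](OC(=O)c2ccccc2)C=CC(=O)[C@]1(O)COC(=O)c1ccccc1 | target

Total step count: 12. Longest linear sequence: 12 steps (1 to 18).

Steps most likely to fail

Step 8. The vinylchromium may add to the wrong face of the C3 formyl group and place the hydroxyl cis to the C2 oxygen; reductive loss of iodine or intermolecular coupling would lower the return further. The fallback sets out from 12 and rejoins the route at 16, fixing C3 by inversion instead of by the facial preference of the ring closure. The cyclisation is run as before and the (1S,2S,3S)-configured C3-epimeric hydroxy enone F1 is carried on. Mitsunobu esterification (PhCO2H, PPh3, DIAD, THF, 0 °C) should displace the activated C3 oxygen with inversion and give the (3R)-benzoate silyl ether F2. HF·pyridine would then free the C7 hydroxyl to give the C7-hydroxy C3-benzoate F3, and BzCl, pyridine and DMAP would convert it into 16.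

Step 6. The hindered propargylic hydroxyl may be activated incompletely, so that the hydroxy aldehyde closes to a lactol and is over-oxidised; the base may also degrade the ethynyl ketone or epimerise C2. The fallback sets out from 9 and rejoins at 12, replacing steps 6 and 7 by a stepwise sequence in which no aldehyde ever faces a free hydroxyl. Selective silylation of the primary hydroxyl (TESCl, imidazole, CH2Cl2, −40 °C) gives the mono-triethylsilyl ether F4, and Dess–Martin periodinane oxidises its only free hydroxyl to the ynone triethylsilyl ether F5. NaI in AcOH then gives the (Z)-β-iodoenone triethylsilyl ether F6. HF·pyridine with pyridine at 0 °C removes the primary triethylsilyl group beside the neopentylic tert-butyldimethylsilyl ether and gives the hydroxy (Z)-iodoenone F7. A second Dess–Martin oxidation delivers 12; the only other carbonyl is a ketone, whose hemiketal cannot be oxidised further.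

Step 7. The acid may isomerise the kinetic (Z)-iodoenone to the (E)-isomer, which cannot cyclise, and may erode the acetonide or silyl ether. The fallback sets out from 9 and rejoins at 12, again replacing steps 6 and 7, and fixes the alkene geometry by syn hydrogenation before any oxidation. Iodination of the terminal alkyne (N-iodosuccinimide, AgNO3 cat., acetone) gives the iodoalkyne diol F8. Diimide, generated from 2-nitrobenzenesulfonohydrazide and Et3N in THF/iPrOH, adds hydrogen cis and should give the (Z)-iodoallylic diol F9. The double Swern oxidation of step 6 then gives 12 without any exposure to acid.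

Further compounds
F1 | step 8 | (1S,2S,3S)-3-hydroxy-1,2-(isopropylidenedioxy)-1-[(tert-butyldimethylsilyloxy)methyl]cyclohex-4-en-6-one (C3 epimer of 14) | CC1(C)O[C@H]2[C@@H](O)C=CC(=O)[C@@]2(CO[Si](C)(C)C(C)(C)C)O1
F2 | step 8 | (1S,2S,3R)-3-benzoyloxy-1,2-(isopropylidenedioxy)-1-[(tert-butyldimethylsilyloxy)methyl]cyclohex-4-en-6-one | CC1(C)O[C@H]2[C@H](OC(=O)c3ccccc3)C=CC(=O)[C@@]2(CO[Si](C)(C)C(C)(C)C)O1
F3 | step 8 | (1S,2S,3R)-3-benzoyloxy-1-(hydroxymethyl)-1,2-(isopropylidenedioxy)cyclohex-4-en-6-one | CC1(C)O[C@H]2[C@H](OC(=O)c3ccccc3)C=CC(=O)[C@@]2(CO)O1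
F4 | step 6 | primary triethylsilyl ether of diol 9 (carbinol epimers) | C#CC(O)[C@@]1(CO[Si](C)(C)C(C)(C)C)OC(C)(C)O[C@H]1CO[Si](CC)(CC)CC
F5 | step 6 | ynone triethylsilyl ether | C#CC(=O)[C@@]1(CO[Si](C)(C)C(C)(C)C)OC(C)(C)O[C@H]1CO[Si](CC)(CC)CC
F6 | step 6 | (Z)-β-iodoenone triethylsilyl ether | CC[Si](CC)(CC)OC[C@@H]1OC(C)(C)O[C@]1(CO[Si](C)(C)C(C)(C)C)C(=O)/C=C\I
F7 | step 6 | (Z)-β-iodoenone primary alcohol | OC[C@@H]1OC(C)(C)O[C@]1(CO[Si](C)(C)C(C)(C)C)C(=O)/C=C\I
F8 | step 7 | iodoalkyne diol (carbinol epimers) | IC#CC(O)[C@@]1(CO[Si](C)(C)C(C)(C)C)OC(C)(C)O[C@H]1CO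
F9 | step 7 | (Z)-iodoallylic diol (carbinol epimers) | I/C=C\C(O)[C@@]1(CO[Si](C)(C)C(C)(C)C)OC(C)(C)O[C@H]1CO
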